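**Retrosynthetic overview**

1. The target is an aromatic acylphloroglucinol (ring A) joined through one CH2 to a 2-acetyl-3,5-dihydroxy-4-methyl-4-geranylcyclohexa-2,5-dien-1-one (ring B). The last bond made is C6(ring B)–CH2, by adding ring B monomer 18 to the ortho-quinone methide released from ring A Mannich base 6.
2. Ring B is cut at C5–C6 and C2–C3 into the 1,3-dianion of acetylacetone (C6–C1–C2 plus the acetyl group) and a methyl(geranyl)malonyl unit (C3–C4–C5) whose two carbonyls differ: acyl imidazolide (future C5) and 2,2-diphenylethyl ester (future C3).
3. Enabling feature: ring B is a cyclic tri-β-carbonyl array in which the oxygenated carbons C1, C3, C5 alternate with the carbanion-type carbons C2, C4, C6. The quaternary C4 (methyl, geranyl) sits between two ring carbonyls, so it is a malonate carbon that can bring the stereocentre in from outside; it also blocks aromatisation and the aldol folding mode, leaving Claisen closure as the only six-ring pathway.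
4. The C4 stereocentre is set by catalytic asymmetric phase-transfer geranylation of a tert-butyl 2,2-diphenylethyl methylmalonate. Which ester becomes C5 and which C3 then fixes the configuration of ring B.
5. Order of rings: ring A is never formed (phloroglucinol is bought and then acylated, geranylated and aminomethylated); ring B is the only ring closed, in step 9; the halves are joined in step 10.

Key step: step 9

Remark on the chemistry: geranyl = (2E)-3,7-dimethylocta-2,6-dien-1-yl. The target is handled as the enol tautomer drawn, in which the quaternary carbon is R. The S sense assigned to step 6 rests on analogy with allylations and benzylations of the same malonate class; the enantiomeric catalyst would be used if the opposite sense were found.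

**Route**

Step 1
Reactants: 1 phloroglucinol (benzene-1,3,5-triol); 2 butanoyl chloride
Product: 3 1-(2,4,6-trihydroxyphenyl)butan-1-one
Conditions: AlCl3 (3 equiv), CH2Cl2/MeNO2, 0 °C → rt; aq. HCl
Reagents that add atoms: none
Why: Friedel–Crafts C-acylation of the symmetrical, highly activated triol should stop at the monoketone because the chelated acyl group deactivates the ring toward a second acylation.

Step 2
Reactants: 3 1-(2,4,6-trihydroxyphenyl)butan-1-one; 4 geranyl bromide
Product: 5 1-(3-geranyl-2,4,6-trihydroxyphenyl)butan-1-one
Conditions: DBU (1.0 equiv), 4 (1.0 equiv), THF, 0 °C → rt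
Reagents that add atoms: none
Why: Base-mediated C-alkylation of the acylphloroglucinol phenolate by the primary allylic bromide (SN2, E geometry retained) should give the mono-C-geranyl compound as a single regioisomer because the two free ring positions of 3 are equivalent, with one equivalent of bromide limiting bis- and O-alkylation.

Step 3
Reactants: 5 1-(3-geranyl-2,4,6-trihydroxyphenyl)butan-1-one
Product: 6 1-[3-(dimethylaminomethyl)-5-geranyl-2,4,6-trihydroxyphenyl]butan-1-one
Conditions: dimethyl(methylidene)ammonium iodide (1.05 equiv), Et3N, CH2Cl2, 0 °C → rt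
Reagents that add atoms: dimethyl(methylidene)ammonium iodide C=[N+](C)C.[I-]
Why: Mannich aminomethylation of the single remaining aromatic C–H by the preformed iminium salt should give the phenolic Mannich base that later serves as a latent ortho-quinone methide.

Step 4
Reactants: 7 2,2,5-trimethyl-1,3-dioxane-4,6-dione
Product: 8 3-tert-butoxy-2-methyl-3-oxopropanoic acid (racemic, configurationally labile)
Conditions: tert-butanol (solvent), reflux
Reagents that add atoms: tert-butanol CC(C)(C)O
Why: Thermal alcoholysis of the cyclic acylal with loss of acetone is the standard entry to malonic acid mono-tert-butyl esters.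

Step 5
Reactants: 8 3-tert-butoxy-2-methyl-3-oxopropanoic acid; 9 2,2-diphenylethanol
Product: 10 1-tert-butyl 3-(2,2-diphenylethyl) 2-methylmalonate (racemic)
Conditions: DCC, 4-(dimethylamino)pyridine (cat.), CH2Cl2, 0 °C → rt
Reagents that add atoms: none
Why: Steglich esterification (carbodiimide activation with acyl transfer through the aminopyridine) should join the half-acid to the primary alcohol without touching the tert-butyl ester.

Step 6
Reactants: 10 1-tert-butyl 3-(2,2-diphenylethyl) 2-methylmalonate; 4 geranyl bromide
Product: 11 1-tert-butyl 3-(2,2-diphenylethyl) (S)-2-geranyl-2-methylmalonate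
Conditions: (S,S)-3,4,5-trifluorophenyl-NAS bromide [N-spiro bis(binaphthyl)azepinium bromide with 3,4,5-trifluorophenyl groups at the 3,3'-positions of one binaphthyl unit] (5 mol %), 50% aq. KOH, toluene, −40 °C
Reagents that add atoms: none
Why: Catalytic asymmetric phase-transfer alkylation of an α-methylmalonate carrying one tert-butyl and one 2,2-diphenylethyl ester, a substrate class alkylated by allylic and benzylic bromides with high enantioselectivity: the chiral ammonium cation ion-pairs with the interfacial enolate and exposes one enantiotopic face to SN2 attack on geranyl bromide, so the quaternary stereocentre is set under catalyst control (expected S) and cannot epimerise afterwards because it bears no hydrogen.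

Step 7
Reactants: 11 1-tert-butyl 3-(2,2-diphenylethyl) (S)-2-geranyl-2-methylmalonate
Product: 13 (R)-3-(2,2-diphenylethoxy)-2-geranyl-2-methyl-3-oxopropanoic acid, via trimethylsilyl ester 12 (not isolated)
Conditions: Me3SiOTf, 2,6-lutidine, CH2Cl2, 0 °C; then aqueous citrate buffer (pH 4)
Reagents that add atoms: none
Why: Silyl triflate converts the tert-butyl ester into the silyl ester with loss of isobutene under lutidine-buffered, proton-free conditions (a known non-acidic tert-butyl ester cleavage), so the acid-sensitive geranyl diene and the primary diphenylethyl ester should survive; the stereocentre is untouched and its descriptor changes from S to R only because the priorities change.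

Step 8
Reactants: 13 (R)-3-(2,2-diphenylethoxy)-2-geranyl-2-methyl-3-oxopropanoic acid
Product: 14 2,2-diphenylethyl (R)-2-geranyl-3-(imidazol-1-yl)-2-methyl-3-oxopropanoate
Conditions: 1,1'-carbonyldiimidazole (1.1 equiv), THF, rt; volatiles removed, used crude
Reagents that add atoms: 1,1'-carbonyldiimidazole O=C(n1ccnc1)n1ccnc1
Why: Carbonyldiimidazole should convert the hindered, non-enolisable acid into its acyl imidazolide under neutral conditions (driven by loss of CO2), giving a carbonyl far more electrophilic than the neighbouring ester, the difference on which step 9 depends.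

Step 9
Reactants: 14 2,2-diphenylethyl (R)-2-geranyl-3-(imidazol-1-yl)-2-methyl-3-oxopropanoate; 15 acetylacetone (pentane-2,4-dione)
Product: 18 (R)-2-acetyl-4-geranyl-3,5-dihydroxy-4-methylcyclohexa-2,5-dien-1-one, via dilithio acetylacetonate 16 (not isolated), via triketo ester 17 (not isolated)
Conditions: 15 (3 equiv), LiN(iPr)2 (6 equiv), THF, 0 °C; add 14, −78 → 0 °C; then tert-butanol (1 equiv), 60 °C; 1 M HCl work-up
Reagents that add atoms: none
Why: Double deprotonation of acetylacetone gives dianion 16, whose terminal carbon is C-acylated by the imidazolide carbonyl of 14 in preference to the much less electrophilic, neopentyl-type diphenylethyl ester, forming the C5–C6 bond of ring B and, after proton transfer to a second equivalent of 16, the dienolate of triketo ester 17; once the surplus dianion has been discharged with tert-butanol, warming should let the diketonate carbon between the two remaining ketone carbonyls (future ring C2) attack the ester carbonyl in a 6-exo-trig Claisen (Dieckmann-type) closure that forms the C2–C3 bond and expels 2,2-diphenylethoxide. The closest known reaction types are the terminal acylation of β-diketone dianions by acyl donors to give 1,3,5-triketones and the biomimetic Claisen folding of 3,5,7-triketo esters into 2-acylcyclohexane-1,3,5-triones, here telescoped into a formal [3+3] annulation. No stereocentre is created: the quaternary carbon comes in from 11 and has no acidic hydrogen, and its configuration in 18 follows solely from which malonyl carbonyl is bonded to the terminal and which to the central carbon of the diketone, that is from imidazolide-over-ester chemoselectivity in the first acylation. The fully substituted carbon next to the ester rules out the aldol (resorcylate) folding and any aromatisation, and the only other closure, O-acylation to an enol lactone, is reversible in the presence of the released alkoxide, whereas C-acylation is pulled to completion by deprotonation of the very acidic triacylmethane product. A non-nucleophilic alkoxide medium is chosen so that the C2 acetyl group is not cleaved and re-attached at C6, a process that would interconvert the enantiomers of 18.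

Step 10
Reactants: 18 (R)-2-acetyl-4-geranyl-3,5-dihydroxy-4-methylcyclohexa-2,5-dien-1-one; 6 1-[3-(dimethylaminomethyl)-5-geranyl-2,4,6-trihydroxyphenyl]butan-1-one
Product: 20 CNP0209203.1, (R)-2-acetyl-6-[(3-butanoyl-5-geranyl-2,4,6-trihydroxyphenyl)methyl]-4-geranyl-3,5-dihydroxy-4-methylcyclohexa-2,5-dien-1-one, via ortho-quinone methide 19 (not isolated)
Conditions: 1,4-dioxane, 80 °C, N2 sweep
Reagents that add atoms: none
Why: The vinylogous acid 18 should protonate the Mannich base, thermal loss of dimethylamine unmasks ortho-quinone methide 19, and Michael addition of the only free ring carbon of 18 (C6 of ring B) with rearomatisation of ring A forges the methylene bridge (the Mannich-base/quinone-methide route to methylene-bridged acylphloroglucinol dimers) without touching the quaternary stereocentre, which can no longer be scrambled by acetyl migration once C6 is substituted.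

**Compound list**

1 | phloroglucinol (benzene-1,3,5-triol) | Oc1cc(O)cc(O)c1 | starting material
2 | butanoyl chloride | CCCC(=O)Cl | starting material
3 | 1-(2,4,6-trihydroxyphenyl)butan-1-one | CCCC(=O)c1c(O)cc(O)cc1O | intermediate
4 | geranyl bromide, (2E)-1-bromo-3,7-dimethylocta-2,6-diene | BrC/C=C(\C)CCC=C(C)C | starting material
5 | 1-(3-geranyl-2,4,6-trihydroxyphenyl)butan-1-one | CCCC(=O)c1c(O)cc(O)c(C/C=C(\C)CCC=C(C)C)c1O | intermediate
6 | 1-[3-(dimethylaminomethyl)-5-geranyl-2,4,6-trihydroxyphenyl]butan-1-one | CCCC(=O)c1c(O)c(C/C=C(\C)CCC=C(C)C)c(O)c(CN(C)C)c1O | intermediate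
7 | 2,2,5-trimethyl-1,3-dioxane-4,6-dione | CC1C(=O)OC(C)(C)OC1=O | starting material
8 | 3-tert-butoxy-2-methyl-3-oxopropanoic acid (racemic) | CC(C(=O)O)C(=O)OC(C)(C)C | intermediate
9 | 2,2-diphenylethanol | OCC(c1ccccc1)c1ccccc1 | starting material
10 | 1-tert-butyl 3-(2,2-diphenylethyl) 2-methylmalonate (racemic) | CC(C(=O)OC(C)(C)C)C(=O)OCC(c1ccccc1)c1ccccc1 | intermediate
11 | 1-tert-butyl 3-(2,2-diphenylethyl) (S)-2-geranyl-2-methylmalonate | CC(C)(C)OC(=O)[C@@](C)(C/C=C(\C)CCC=C(C)C)C(=O)OCC(c1ccccc1)c1ccccc1 | intermediate
12 | 1-(2,2-diphenylethyl) 3-trimethylsilyl (S)-2-geranyl-2-methylmalonate | C[Si](C)(C)OC(=O)[C@@](C)(C/C=C(\C)CCC=C(C)C)C(=O)OCC(c1ccccc1)c1ccccc1 | intermediate (not isolated)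
13 | (R)-3-(2,2-diphenylethoxy)-2-geranyl-2-methyl-3-oxopropanoic acid | OC(=O)[C@@](C)(C/C=C(\C)CCC=C(C)C)C(=O)OCC(c1ccccc1)c1ccccc1 | intermediate
14 | 2,2-diphenylethyl (R)-2-geranyl-3-(imidazol-1-yl)-2-methyl-3-oxopropanoate | O=C(n1ccnc1)[C@@](C)(C/C=C(\C)CCC=C(C)C)C(=O)OCC(c1ccccc1)c1ccccc1 | intermediate
15 | acetylacetone (pentane-2,4-dione) | CC(=O)CC(C)=O | starting material
16 | dilithio acetylacetonate (1,3-dianion of pentane-2,4-dione, dilithium salt) | C=C([O-])C=C(C)[O-].[Li+].[Li+] | intermediate (not isolated)
17 | 2,2-diphenylethyl (R)-2-geranyl-2-methyl-3,5,7-trioxooctanoate (present as its lithium dienolate) | CC(=O)CC(=O)CC(=O)[C@@](C)(C/C=C(\C)CCC=C(C)C)C(=O)OCC(c1ccccc1)c1ccccc1 | intermediate (not isolated)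
18 | (R)-2-acetyl-4-geranyl-3,5-dihydroxy-4-methylcyclohexa-2,5-dien-1-one | CC(=O)C1=C(O)[C@](C)(C/C=C(\C)CCC=C(C)C)C(O)=CC1=O | intermediate
19 | ortho-quinone methide of 6: 2-butanoyl-4-geranyl-3,5-dihydroxy-6-methylidenecyclohexa-2,4-dien-1-one | CCCC(=O)C1=C(O)C(C/C=C(\C)CCC=C(C)C)=C(O)C(=C)C1=O | intermediate (not isolated)
20 | CNP0209203.1, (R)-2-acetyl-6-[(3-butanoyl-5-geranyl-2,4,6-trihydroxyphenyl)methyl]-4-geranyl-3,5-dihydroxy-4-methylcyclohexa-2,5-dien-1-one | CCCC(=O)c1c(O)c(C/C=C(\C)CCC=C(C)C)c(O)c(CC2=C(O)[C@@](C)(C/C=C(\C)CCC=C(C)C)C(O)=C(C(C)=O)C2=O)c1O | target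

**Step count and risks**

Total step count: 10. Longest linear sequence: 7 steps (steps 4, 5, 6, 7, 8, 9, 10, from 2,2,5-trimethyl-1,3-dioxane-4,6-dione); the ring A branch (steps 1–3) joins in step 10.

Steps most likely to fail:

Step 9. The stabilised diketonate may be too weak a nucleophile for the hindered ester, so that the sequence stalls at the open chain or diverts to O-acylation (enol lactone formation). The strongly basic dianion may also trigger β-elimination of the diphenylethyl ester, or attack both malonyl carbonyls and erode the enantiomeric purity. The fallback reverses the order of the two ring bonds; it sets out from 11 and comes back at 18. The diphenylethyl ester of 11 is saponified selectively (1 M KOH, MeOH/THF, rt; the tert-butyl ester is inert) to (S)-3-tert-butoxy-2-geranyl-2-methyl-3-oxopropanoic acid F1. This is converted with 1-chloro-N,N,2-trimethylprop-1-en-1-amine (CH2Cl2, 0 °C) into tert-butyl (R)-3-chloro-2-geranyl-2-methyl-3-oxopropanoate F2. C-acylation of acetylacetone 15 at its central carbon under soft enolisation (MgCl2, pyridine, CH2Cl2) gives tert-butyl (S)-4-acetyl-2-geranyl-2-methyl-3,5-dioxohexanoate F3, in which the C2–C3 bond of ring B already exists. LiN(iPr)2 (3 equiv, THF, −78 °C → rt) then forms the terminal-methyl dianion, which closes ring B by Dieckmann attack on the tert-butyl ester (C5–C6 bond last; either acetyl group gives the same product) and delivers 18. The malonyl carbonyls keep the same assignment as in the main route (former tert-butyl ester carbon = C5), so the same enantiomer results.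

Step 10. Prolonged heating in the presence of the liberated amine may cause retro-Michael fragmentation and recombination of the methylene-bridged product (scrambling toward symmetrical dimers), or the quinone methide may oligomerise before it is captured. The fallback reverses the polarity of the coupling; it sets out from 18 (with 5 as partner) and comes back at 20. Trione 18 is aminomethylated at C6 (dimethyl(methylidene)ammonium iodide, Et3N, CH2Cl2, 0 °C) to (R)-2-acetyl-6-(dimethylaminomethyl)-4-geranyl-3,5-dihydroxy-4-methylcyclohexa-2,5-dien-1-one F4. In NaOAc/AcOH at rt this loses dimethylamine to the exocyclic enone (S)-2-acetyl-4-geranyl-3-hydroxy-4-methyl-6-methylidenecyclohex-2-ene-1,5-dione F5. The single free aromatic carbon of 5 adds to F5 in a Friedel–Crafts-type conjugate addition to give 20 under mildly acidic, non-equilibrating conditions.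

Step 6. Facial discrimination may be poor, or the sense of induction opposite, with the long and flexible geranyl electrophile, leaving material of insufficient enantiomeric purity. The fallback replaces asymmetric catalysis by resolution; it sets out from 10 and comes back at 11. Racemic alkylation (NaH, geranyl bromide 4, THF, 0 °C → rt) gives racemic 1-tert-butyl 3-(2,2-diphenylethyl) 2-geranyl-2-methylmalonate F6. Preparative supercritical-fluid chromatography on a chiral stationary phase (amylose tris(3,5-dimethylphenylcarbamate)) separates it into 11 and the unwanted 1-tert-butyl 3-(2,2-diphenylethyl) (R)-2-geranyl-2-methylmalonate F7, which is set aside; the absolute configuration of 11 is then confirmed by correlation.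

**Further compounds**

F1 | step 9 | (S)-3-tert-butoxy-2-geranyl-2-methyl-3-oxopropanoic acid | CC(C)(C)OC(=O)[C@@](C)(C/C=C(\C)CCC=C(C)C)C(=O)O
F2 | step 9 | tert-butyl (R)-3-chloro-2-geranyl-2-methyl-3-oxopropanoate | CC(C)(C)OC(=O)[C@@](C)(C/C=C(\C)CCC=C(C)C)C(=O)Cl
F3 | step 9 | tert-butyl (S)-4-acetyl-2-geranyl-2-methyl-3,5-dioxohexanoate | CC(C)(C)OC(=O)[C@@](C)(C/C=C(\C)CCC=C(C)C)C(=O)C(C(C)=O)C(C)=O
F4 | step 10 | (R)-2-acetyl-6-(dimethylaminomethyl)-4-geranyl-3,5-dihydroxy-4-methylcyclohexa-2,5-dien-1-one | CC(=O)C1=C(O)[C@](C)(C/C=C(\C)CCC=C(C)C)C(O)=C(CN(C)C)C1=O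
F5 | step 10 | (S)-2-acetyl-4-geranyl-3-hydroxy-4-methyl-6-methylidenecyclohex-2-ene-1,5-dione | CC(=O)C1=C(O)[C@](C)(C/C=C(\C)CCC=C(C)C)C(=O)C(=C)C1=O
F6 | step 6 | racemic 1-tert-butyl 3-(2,2-diphenylethyl) 2-geranyl-2-methylmalonate | CC(C)(C)OC(=O)C(C)(C/C=C(\C)CCC=C(C)C)C(=O)OCC(c1ccccc1)c1ccccc1
F7 | step 6 | 1-tert-butyl 3-(2,2-diphenylethyl) (R)-2-geranyl-2-methylmalonate | CC(C)(C)OC(=O)[C@](C)(C/C=C(\C)CCC=C(C)C)C(=O)OCC(c1ccccc1)c1ccccc1
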